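Readings and results come from a simulation with made-up constants.

Time is where these runs part from a steady reaction: from 8.00 min to 15.0 min in the delta run the clock advances by a factor 1.88, but the target grows by a factor 3.52.

| flask | starting material | precatalyst | remark |
|---|---|---|---|
| delta | 0.027 M | 5.4 µM | run made earlier |
| beta | 0.11 M | 5.4 µM | run made earlier |
| epsilon | 0.054 M | 8.1 µM | run made earlier |
| flask | 0.054 M | 5.4 µM |  |

| run | time / min | target / % | starting material / % |
|---|---|---|---|
| delta | 8.00 | 12.9 | 86.4 |
| delta | 12.0 | 29.3 | 70.6 |
| delta | 15.0 | 45.4 | 54.6 |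
| delta | 25.0 | 95.9 | 4.2 |
| delta | 40.0 | 99.9 | 0 |
| delta | 60.0 | 99.4 | 0 |
| delta | 90.0 | 99.3 | 0.2 |
| beta | 5.00 | 1.3 | 98.4 |
| beta | 15.0 | 13.3 | 87.6 |
| beta | 25.0 | 33.9 | 66.0 |
| beta | 40.0 | 79.9 | 20.3 |
| beta | 50.0 | 100.0 | 0 |
| beta | 80.0 | 100.5 | 0 |
| beta | 90.0 | 99.9 | 0 |
| epsilon | 8.00 | 10.5 | 88.9 |
| epsilon | 25.0 | 90.1 | 9.5 |
| epsilon | 40.0 | 99.9 | 0 |
| epsilon | 60.0 | 100.1 | 0.1 |
| epsilon | 90.0 | 99.4 | 0 |

(readings scatter by 0.5 percentage points)

* factor on the rate of making target when 20 % of the starting material are converted if precatalyst is charged twice over
* factor on the rate when 20 % of the starting material are converted if precatalyst is charged at 50 µM instead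

The bench rule of thumb says that a catalyst works at a steady pace, so the rate follows the charge: a factor 2 for the doubled charge and 9.26 at 50 µM. That rule needs target in proportion to time, and its border is in the ratio above: the target factor equals the time factor squared, 3.52.

So we count turnovers (the turnover number), N, the target made per precatalyst charged. If N grows with time squared, one number describes a run, the time of the first turnover:

τ = t / √N

At 15.0 min in the delta run this reads 0.315 min, and we call it the first-turnover time, the time by which target equal to one charge of precatalyst has been made. The beta run at 25.0 min reads 0.301 min and the epsilon run at 8.00 min reads 0.302 min, close together across these charges, so we hold τ fixed.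

In the flask, 20 % conversion needs

N = 2000, reached at t = τ·√N = 14.1 min

With τ fixed, the rate grows in proportion to the charge of precatalyst and to t. At a fixed conversion t falls as the square root of the charge, so the rate rises with that square root:

doubled charge: 1.41; at 50 µM: 3.04

The second number is an extrapolation: 50 µM lies above the 8.1 µM of the epsilon run, the largest charge in the runs.

The forecast gives 1.45 and 3.2, and it reads the runs as “active catalyst slowly accumulating from the precatalyst”.

The flask gives 1.44 and 3.15.

    starting material + enzyme ⇌ complex (K = 460 M⁻¹, k = 26000 M⁻¹ s⁻¹)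
    complex → enzyme + target (k = 2500 min⁻¹)
    precatalyst ⇌ enzyme (K = 0.620, k = 0.0100 min⁻¹)

With our τ of 0.315 min the flask should reach 20 % conversion at 14.1 min, and it does so at 13.46 min. For the flask with the doubled charge, τ gives a factor 0.706 on that time, against 0.702 from the run. The rate constant of complex going on to enzyme and target is 1.5 × 10⁵ h⁻¹, far larger than the 0.60 h⁻¹ of precatalyst turning into enzyme. At 20 % conversion in the flask, precatalyst is 87.5 % of the catalyst and complex is 11.5 %.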